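## Structural features

The target is the 3-O-gallate of a flavan-3,4-diol. Ring A (phloroglucinol type, hydroxyls at C5 and C7) is fused to the pyran ring C, which carries the 3,4-dihydroxyphenyl ring B on C2, a 3,4,5-trihydroxybenzoyl ester on O3 and a free hydroxyl on C4. The SMILES is read as (2R,3S,4S): C2, C3 and C4 are contiguous stereocentres on ring C, the C2 aryl and C3 acyloxy groups are trans, and the C3 acyloxy and C4 hydroxyl groups are cis. C3 and C4 are neighbouring oxygen-bearing carbons, and both can be traced back to aldehyde carbons: C4 to the formyl carbon of a ring A salicylaldehyde, C3 to the formyl carbon of an O-aryl mandelaldehyde whose benzylic carbon is C2. This vicinal-diol bond C3–C4, held next to the aryl ether O1–C2, is the feature the key step exploits. The C4 hydroxyl is benzylic to a 2,4,6-trioxygenated ring, so acid ionises it (epimerisation, self-condensation) and catalytic hydrogenation is liable to cleave it; benzyl ethers and acid-labile groups are therefore ruled out for the phenols. The galloyl ester sits on one oxygen of a cis-diol and can migrate to O4 under base, and the catechol and pyrogallol units oxidise in basic air. The real difficulty is threefold: the cis-3,4-diol on the face opposite the C2 aryl group, the distinction between O3 and O4, and the release of seven phenols without touching C4–O or the ester.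

## Logic of the disconnections

In one sentence: ring C is closed by a samarium diiodide pinacol coupling between the two aldehyde carbons of 11.

18 to 17: the seven aryl O–Si bonds are cut. The phenols must be freed last, by a method that is neither reductive, nor strongly acidic, nor basic, which points to silyl ethers and buffered fluoride. Nothing is gained in skeleton; the demand is that C4–OH and the ester stay where they are.

17 to 12 and 16: the ester bond between O3 and the galloyl carbonyl is cut. This removes a symmetrical acyl unit and leaves a cis-diol. The forward step must acylate the equatorial O3 in the presence of the pseudoaxial, peri-hindered O4 and must not allow acyl migration.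

12 to 11: the C3–C4 bond is cut. Ring C opens, the stereocentres C3 and C4 disappear together, and two aldehydes of like polarity appear on a chain that holds only the C2 stereocentre. The forward step must couple two electrophilic carbons reductively, faster than 11 can enolise, with the two oxygens cis and on the face opposite the C2 aryl group.

11 to 10 to 9: no skeletal bond is cut; the two formyl groups are taken back to a diol and then to an ester plus an aryl aldehyde. The labile α-aryloxy aldehyde thus exists for one step only, and C2 is carried as a stable ester through the fragment union. The oxidation must be free of base.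

9 to 2 and 8: the O1–C2 bond is cut. This is the convergent union of the ring A and ring B fragments and fixes C2 by inversion of a carbinol. The forward step needs a clean SN2 displacement at an electron-rich benzylic carbon and must tolerate the free formyl group.

8 to 7 to 4 and 5: the C2–H bond (hydride addition to a ketone) and the bond between ring B and C2 (acylation of an aryl Grignard reagent) are cut. The stereocentre then comes from a catalyst, and the carbon skeleton from an aryl bromide and a C2 diester. High enantioselectivity is required.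

2 to 1, 4 to 3, 16 to 15 to 13: only O–Si bonds and the acyl C–Cl bond are cut. All three fragments come from commercial phenols; the one selectivity needed is to leave the hydrogen-bonded ortho hydroxyl of 1 free.

## Other disconnections considered

Alternative 1: cut of the C4–O bond, the first plan that comes to mind. The forward key step is a benzylic oxidation (DDQ, water) at C4 of the silyl-protected (+)-catechin 3-O-gallate A1, obtained from commercial (+)-catechin or from a 1,3-diarylpropene by asymmetric dihydroxylation and cyclisation, to give 17. The C4 cation forms next to the galloyl ester, whose carbonyl oxygen should capture it. The resulting cyclic acyloxonium ion opens with water to a cis hydroxy ester without control over which oxygen keeps the acyl group, and stereoelectronics favour the axial ester, here O4. The product carbinol is also more easily oxidised than A1. The chosen plan places both oxygens before the acyl group arrives and so avoids this scrambling.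

Alternative 2: cut of the C4–C4a bond. The forward key step is a Lewis acid promoted Friedel–Crafts hydroxyalkylation in which the phloroglucinol ring of aldehyde A2 attacks the formyl carbon, with the gallate already in place. The product carbinol ionises more easily than the aldehyde reacts, so the acid needed for ring closure should also epimerise C4 and lead to diarylmethane by-products. A2 is an α-acyloxy aldehyde that epimerises readily, and it requires an anti-1,2-diol with differentiated oxygens from a separate asymmetric sequence. C4 would be set without a strong control element, whereas the pinacol plan fixes it by chelation.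

Alternative 3: cut of O1–C2 and C3–C4 together. The forward key step is a hetero-Diels–Alder reaction of the ortho-quinone methide A3, generated from 2 and trimethyl orthoformate under acid, with the (E)-enol gallate A4, giving the 4-methoxychroman A5. This is the most convergent plan, but all three stereocentres would arise from achiral partners, so absolute control rests on a chiral catalyst for a weakly donating enol ester. The usual endo preference of such cycloadditions gives the 2,4-cis arrangement where the target is 2,4-trans. The C4 methyl ether would then have to be exchanged for hydroxyl through the very cation that scrambles C4. The chosen plan sets C2 by reliable catalysis and lets it direct C3 and C4.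

Key step: step 8

Remarks before the steps. TBS = tert-butyldimethylsilyl, TIPS = triisopropylsilyl; TBSO and TIPSO are the corresponding silyloxy groups. Flavan numbering (O1, C2, C3, C4, C4a, C5 to C8, C8a) is used throughout. Assumption: the benzylic C4–O bond is taken to be at risk under hydrogenolytic debenzylation, which is why all phenols are carried as silyl ethers.

## Steps

Step 1
Reactants: 1 2,4,6-trihydroxybenzaldehyde
Product: 2 2-hydroxy-4,6-bis(TIPSO)benzaldehyde
Conditions: i-Pr3SiCl (2.1 equiv), imidazole (4.5 equiv), DMF, 0 °C to rt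
Reagents that add atoms: triisopropylsilyl chloride, CC(C)[Si](Cl)(C(C)C)C(C)C
Why: Selective O-silylation: the 4-hydroxyl and one ortho hydroxyl react, while the remaining ortho hydroxyl is locked in a hydrogen bond to the formyl group, as in the known partial alkylations of this aldehyde. TIPS is chosen for ring A because one of these ethers later sits next to the C4 alkoxide, where a smaller silyl group could migrate from the phenol oxygen.

Step 2
Reactants: 3 4-bromobenzene-1,2-diol
Product: 4 4-bromo-1,2-bis(TBSO)benzene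
Conditions: t-BuMe2SiCl (2.3 equiv), imidazole (5 equiv), DMF, rt
Reagents that add atoms: tert-butyldimethylsilyl chloride, CC(C)(C)[Si](C)(C)Cl
Why: Standard silylation of both catechol hydroxyls; the aryl bromide is untouched.

Step 3
Reactants: 4 4-bromo-1,2-bis(TBSO)benzene; 5 dimethyl oxalate
Product: 7 methyl 2-[3,4-bis(TBSO)phenyl]-2-oxoacetate, via arylmagnesium bromide 6 (not isolated)
Conditions: Mg (1.3 equiv), I2 (cat.), THF, 50 °C; then added to 5 (2.5 equiv), THF, −78 °C; aq. NH4Cl
Reagents that add atoms: none
Why: Grignard formation and acylation with an excess of the diester at low temperature by inverse addition; the magnesium hemiketal alkoxide should survive until work-up, so the aryl group adds once and the aryl glyoxylate is released on quenching.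

Step 4
Reactants: 7 methyl 2-[3,4-bis(TBSO)phenyl]-2-oxoacetate
Product: 8 methyl (2S)-2-[3,4-bis(TBSO)phenyl]-2-hydroxyacetate
Conditions: RuCl[(R,R)-TsDPEN](p-cymene) (1 mol%), HCO2H/Et3N (5:2), DMF, 25 °C
Reagents that add atoms: none
Why: Noyori–Ikariya asymmetric transfer hydrogenation of an aryl α-keto ester, with hydride and proton passing in an outer-sphere six-membered transition state in which the aryl group lies against the cymene ligand. The (R,R)-catalyst gives (R)-1-arylethanols from aryl methyl ketones and should deliver hydride to the same face here; because CO2Me outranks the aryl group, that product is described as S.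

Step 5
Reactants: 2 2-hydroxy-4,6-bis(TIPSO)benzaldehyde; 8 methyl (2S)-2-[3,4-bis(TBSO)phenyl]-2-hydroxyacetate
Product: 9 methyl (2R)-2-[3,4-bis(TBSO)phenyl]-2-[2-formyl-3,5-bis(TIPSO)phenoxy]acetate
Conditions: PPh3 (1.3 equiv), DIAD (1.3 equiv, slow addition), toluene, 0 °C to rt
Reagents that add atoms: none
Why: Mitsunobu etherification: the acidic ortho-formyl phenol 2 displaces the oxyphosphonium group of 8 by SN2 with inversion, turning the S carbinol into the R aryl ether carbon that becomes C2. The α-ester group disfavours ionisation at the electron-rich benzylic carbon and so protects the enantiomeric purity.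

Step 6
Reactants: 9 methyl (2R)-2-[3,4-bis(TBSO)phenyl]-2-[2-formyl-3,5-bis(TIPSO)phenoxy]acetate
Product: 10 (2R)-2-[3,4-bis(TBSO)phenyl]-2-[2-(hydroxymethyl)-3,5-bis(TIPSO)phenoxy]ethan-1-ol
Conditions: LiBH4 (3 equiv), THF, 0 °C to rt; pH 7 phosphate buffer
Reagents that add atoms: none
Why: Hydride reduction: LiBH4 reduces the aldehyde at once and the methyl ester more slowly, without a strongly basic medium, so C2 should keep its configuration. Aryl silyl ethers are inert to it.

Step 7
Reactants: 10 (2R)-2-[3,4-bis(TBSO)phenyl]-2-[2-(hydroxymethyl)-3,5-bis(TIPSO)phenoxy]ethan-1-ol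
Product: 11 2-{(1R)-1-[3,4-bis(TBSO)phenyl]-2-oxoethoxy}-4,6-bis(TIPSO)benzaldehyde
Conditions: Dess–Martin periodinane (2.6 equiv), NaHCO3 (10 equiv), CH2Cl2, 0 °C to rt; aq. Na2S2O3/NaHCO3 wash; used at once without chromatography
Reagents that add atoms: none
Why: Dess–Martin oxidation of both primary alcohols under bicarbonate buffer, free of amine base. The α-aryl-α-aryloxy aldehyde of 11 enolises easily, so it is not chromatographed and is taken cold into step 8.

Step 8
Reactants: 11 2-{(1R)-1-[3,4-bis(TBSO)phenyl]-2-oxoethoxy}-4,6-bis(TIPSO)benzaldehyde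
Product: 12 (2R,3S,4S)-2-[3,4-bis(TBSO)phenyl]-5,7-bis(TIPSO)chromane-3,4-diol
Conditions: SmI2 (3 equiv, 0.1 M in THF), t-BuOH (3 equiv), THF, −78 °C, slow addition of 11 (final 0.01 M), then −40 °C; pH 7 phosphate buffer
Reagents that add atoms: none
Why: Samarium diiodide pinacol cyclisation, a union of two electrophilic carbonyl carbons through ketyl chemistry. Electron transfer to the conjugated ring A aldehyde gives the C4 ketyl, whose trivalent samarium counter-ion also binds the C3 aldehyde oxygen; the C3–C4 bond forms inside this chelate by 6-exo-trig attack of the ketyl carbon on the bound carbonyl, which closes ring C, and a second electron transfer gives the samarium diolate that is protonated on work-up. The closest known reaction type is the SmI2 cyclisation of 1,6-dialdehydes to cis-cyclohexane-1,2-diols. C3 and C4 are set together: the oxygen–samarium–oxygen bridge holds the two oxygens on the same face, hence 3,4-cis. The face is fixed by C2: in the chair-like transition state the C2 aryl group is equatorial, the C4 oxygen is pushed pseudoaxial by the peri C5 silyl ether (allylic 1,3-strain), and the bridged C3 oxygen gauche to it must then be equatorial, that is trans to the aryl group, which gives 3S,4S. The step needs ring closure to win over intermolecular coupling and over loss of the aryloxide from an aliphatic ketyl; high dilution, slow addition at −78 °C and the easier reduction of the aryl aldehyde should secure this. t-BuOH protonates the samarium alkoxides, so the medium should not become basic enough to enolise unreacted 11.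

Step 9
Reactants: 13 3,4,5-trihydroxybenzoic acid (gallic acid)
Product: 15 3,4,5-tris(TBSO)benzoic acid, via silyl ester 14 (not isolated)
Conditions: t-BuMe2SiCl (4.4 equiv), imidazole (9 equiv), DMF, rt; then AcOH/THF/H2O (3:1:1), rt
Reagents that add atoms: tert-butyldimethylsilyl chloride, CC(C)(C)[Si](C)(C)Cl
Why: Exhaustive silylation of the three phenols and the carboxyl group, then selective hydrolysis of the much more labile silyl ester by dilute acetic acid, which leaves aryl silyl ethers intact.

Step 10
Reactants: 15 3,4,5-tris(TBSO)benzoic acid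
Product: 16 3,4,5-tris(TBSO)benzoyl chloride
Conditions: (COCl)2 (1.5 equiv), DMF (cat.), CH2Cl2, 0 °C to rt; evaporated and used crude
Reagents that add atoms: oxalyl chloride, O=C(Cl)C(=O)Cl
Why: Acid chloride formation through the Vilsmeier-type chloroiminium catalyst; the by-products are gases and contact of the aryl silyl ethers with HCl is short.

Step 11
Reactants: 12 (2R,3S,4S)-2-[3,4-bis(TBSO)phenyl]-5,7-bis(TIPSO)chromane-3,4-diol; 16 3,4,5-tris(TBSO)benzoyl chloride
Product: 17 (2R,3S,4S)-2-[3,4-bis(TBSO)phenyl]-4-hydroxy-5,7-bis(TIPSO)chroman-3-yl 3,4,5-tris(TBSO)benzoate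
Conditions: Me2SnCl2 (10 mol%), i-Pr2NEt (1.5 equiv), 16 (1.1 equiv), THF, 0 °C to rt
Reagents that add atoms: none
Why: Organotin-catalysed regioselective monoacylation of a cis-1,2-diol: Me2SnCl2 forms a five-membered dimethylstannylene acetal in which the equatorial oxygen, here O3, is the nucleophilic one, as in the stannylene chemistry of cis-diols on pyranosides. O4 is pseudoaxial and screened by the peri TIPS ether, and the weak hindered amine should not trigger acyl migration.

Step 12
Reactants: 17 (2R,3S,4S)-2-[3,4-bis(TBSO)phenyl]-4-hydroxy-5,7-bis(TIPSO)chroman-3-yl 3,4,5-tris(TBSO)benzoate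
Product: 18 (2R,3S,4S)-2-(3,4-dihydroxyphenyl)-4,5,7-trihydroxychroman-3-yl 3,4,5-trihydroxybenzoate
Conditions: Bu4NF (8 equiv), AcOH (9 equiv), THF, 0 °C, argon; reverse-phase (C18) chromatography, water/MeCN
Reagents that add atoms: none
Why: Fluoride cleavage of all seven aryl silyl ethers; aryloxides are good leaving groups on silicon, so buffered fluoride should suffice at 0 °C. The acetic acid keeps phenoxide from building up (which would move the galloyl group to the cis O4 and expose the pyrogallol to oxidation) and is too weak to ionise the C4 carbinol; no reductive step touches C4–O.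

## Compound list

1 | 2,4,6-trihydroxybenzaldehyde | O=Cc1c(O)cc(O)cc1O | starting material
2 | 2-hydroxy-4,6-bis(triisopropylsilyloxy)benzaldehyde | O=Cc1c(O)cc(O[Si](C(C)C)(C(C)C)C(C)C)cc1O[Si](C(C)C)(C(C)C)C(C)C | intermediate
3 | 4-bromobenzene-1,2-diol | Oc1ccc(Br)cc1O | starting material
4 | 4-bromo-1,2-bis(tert-butyldimethylsilyloxy)benzene | Brc1ccc(O[Si](C)(C)C(C)(C)C)c(O[Si](C)(C)C(C)(C)C)c1 | intermediate
5 | dimethyl oxalate | COC(=O)C(=O)OC | starting material
6 | [3,4-bis(tert-butyldimethylsilyloxy)phenyl]magnesium bromide | Br[Mg]c1ccc(O[Si](C)(C)C(C)(C)C)c(O[Si](C)(C)C(C)(C)C)c1 | intermediate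
7 | methyl 2-[3,4-bis(tert-butyldimethylsilyloxy)phenyl]-2-oxoacetate | COC(=O)C(=O)c1ccc(O[Si](C)(C)C(C)(C)C)c(O[Si](C)(C)C(C)(C)C)c1 | intermediate
8 | methyl (2S)-2-[3,4-bis(tert-butyldimethylsilyloxy)phenyl]-2-hydroxyacetate | COC(=O)[C@H](c1ccc(O[Si](C)(C)C(C)(C)C)c(O[Si](C)(C)C(C)(C)C)c1)O | intermediate
9 | methyl (2R)-2-[3,4-bis(tert-butyldimethylsilyloxy)phenyl]-2-[2-formyl-3,5-bis(triisopropylsilyloxy)phenoxy]acetate | COC(=O)[C@@H](c1ccc(O[Si](C)(C)C(C)(C)C)c(O[Si](C)(C)C(C)(C)C)c1)Oc1cc(O[Si](C(C)C)(C(C)C)C(C)C)cc(O[Si](C(C)C)(C(C)C)C(C)C)c1C=O | intermediate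
10 | (2R)-2-[3,4-bis(tert-butyldimethylsilyloxy)phenyl]-2-[2-(hydroxymethyl)-3,5-bis(triisopropylsilyloxy)phenoxy]ethan-1-ol | OC[C@@H](c1ccc(O[Si](C)(C)C(C)(C)C)c(O[Si](C)(C)C(C)(C)C)c1)Oc1cc(O[Si](C(C)C)(C(C)C)C(C)C)cc(O[Si](C(C)C)(C(C)C)C(C)C)c1CO | intermediate
11 | 2-{(1R)-1-[3,4-bis(tert-butyldimethylsilyloxy)phenyl]-2-oxoethoxy}-4,6-bis(triisopropylsilyloxy)benzaldehyde | O=C[C@@H](c1ccc(O[Si](C)(C)C(C)(C)C)c(O[Si](C)(C)C(C)(C)C)c1)Oc1cc(O[Si](C(C)C)(C(C)C)C(C)C)cc(O[Si](C(C)C)(C(C)C)C(C)C)c1C=O | intermediate
12 | (2R,3S,4S)-2-[3,4-bis(tert-butyldimethylsilyloxy)phenyl]-5,7-bis(triisopropylsilyloxy)chromane-3,4-diol | O[C@@H]1[C@@H](c2ccc(O[Si](C)(C)C(C)(C)C)c(O[Si](C)(C)C(C)(C)C)c2)Oc2cc(O[Si](C(C)C)(C(C)C)C(C)C)cc(O[Si](C(C)C)(C(C)C)C(C)C)c2[C@@H]1O | intermediate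
13 | 3,4,5-trihydroxybenzoic acid (gallic acid) | O=C(O)c1cc(O)c(O)c(O)c1 | starting material
14 | tert-butyldimethylsilyl 3,4,5-tris(tert-butyldimethylsilyloxy)benzoate | CC(C)(C)[Si](C)(C)OC(=O)c1cc(O[Si](C)(C)C(C)(C)C)c(O[Si](C)(C)C(C)(C)C)c(O[Si](C)(C)C(C)(C)C)c1 | intermediate
15 | 3,4,5-tris(tert-butyldimethylsilyloxy)benzoic acid | O=C(O)c1cc(O[Si](C)(C)C(C)(C)C)c(O[Si](C)(C)C(C)(C)C)c(O[Si](C)(C)C(C)(C)C)c1 | intermediate
16 | 3,4,5-tris(tert-butyldimethylsilyloxy)benzoyl chloride | O=C(Cl)c1cc(O[Si](C)(C)C(C)(C)C)c(O[Si](C)(C)C(C)(C)C)c(O[Si](C)(C)C(C)(C)C)c1 | intermediate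
17 | (2R,3S,4S)-2-[3,4-bis(tert-butyldimethylsilyloxy)phenyl]-4-hydroxy-5,7-bis(triisopropylsilyloxy)chroman-3-yl 3,4,5-tris(tert-butyldimethylsilyloxy)benzoate | O=C(O[C@@H]1[C@@H](c2ccc(O[Si](C)(C)C(C)(C)C)c(O[Si](C)(C)C(C)(C)C)c2)Oc2cc(O[Si](C(C)C)(C(C)C)C(C)C)cc(O[Si](C(C)C)(C(C)C)C(C)C)c2[C@@H]1O)c1cc(O[Si](C)(C)C(C)(C)C)c(O[Si](C)(C)C(C)(C)C)c(O[Si](C)(C)C(C)(C)C)c1 | intermediate
18 | (2R,3S,4S)-2-(3,4-dihydroxyphenyl)-4,5,7-trihydroxychroman-3-yl 3,4,5-trihydroxybenzoate | O=C(O[C@@H]1[C@@H](c2ccc(O)c(O)c2)Oc2cc(O)cc(O)c2[C@@H]1O)c1cc(O)c(O)c(O)c1 | target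

## Step count and least certain steps

Total: 12 steps. Longest linear sequence: 9 steps (steps 2, 3, 4, 5, 6, 7, 8, 11 and 12).

Step 8 (key step). Most likely failures:
- loss of configuration at C2 by enolisation of 11 before it couples, or a base-triggered intramolecular aldol closure of 11 onto the ring A aldehyde, during step 7 or the slow addition;
- intermolecular pinacol coupling, or reductive loss of the aryloxide if the aliphatic aldehyde is reduced first;
- incomplete cis or facial selectivity if the chelate is not maintained.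

Fallback: it sets out from 9 and comes back at 12, avoids any isolated α-aryloxy aldehyde and replaces the reductive coupling by alkene chemistry.
- The aryl aldehyde of 9 is methylenated without base (CH2I2, Zn, Ti(OiPr)4, THF; Takai conditions) to methyl (2R)-2-[3,4-bis(TBSO)phenyl]-2-[2-ethenyl-3,5-bis(TIPSO)phenoxy]acetate F1.
- Reduction with i-Bu2AlH at −78 °C, then Ph3P=CH2 added to the cold aluminium hemiacetal, should give 1-{[(1S)-1-[3,4-bis(TBSO)phenyl]prop-2-en-1-yl]oxy}-2-ethenyl-3,5-bis(TIPSO)benzene F2.
- Ring-closing metathesis with the second-generation Grubbs catalyst RuCl2(=CHPh)(PCy3)(H2IMes) closes C3=C4 to (2S)-2-[3,4-bis(TBSO)phenyl]-5,7-bis(TIPSO)-2H-chromene F3.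
- Upjohn dihydroxylation (OsO4 cat., N-methylmorpholine N-oxide, acetone/water) from the face opposite the C2 aryl group gives 12.

Step 5. Most likely failures: partial ionisation of the oxyphosphonium intermediate at the electron-rich benzylic carbon, which would erode the enantiomeric purity; sluggish reaction of the hydrogen-bonded phenol; and a base-induced 5-exo aldol closure of 9 between its acidic C2–H and the ortho formyl group, leading towards a benzofuran.

Fallback: it sets out from 7 (with 2) and comes back at 9, and replaces the substitution by a carbene O–H insertion.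
- Condensation of 7 with tosylhydrazine gives methyl (2Z)-2-[3,4-bis(TBSO)phenyl]-2-(2-tosylhydrazinylidene)acetate F4.
- DBU converts it into methyl 2-diazo-2-[3,4-bis(TBSO)phenyl]acetate F5.
- Enantioselective insertion of the derived metal carbene into the O–H bond of 2 (PdCl2(PhCN)2, chiral spiro-bisoxazoline ligand, NaB[3,5-(CF3)2C6H3]4, CHCl3, ligand enantiomer chosen for the R product) gives 9.
Here C2 is set by the catalyst in a proton transfer step, and neither a benzylic cation nor a basic medium is involved.

Step 11. Most likely failures: competing acylation at O4, double acylation, or migration of the galloyl group from O3 to the cis O4 during reaction or chromatography.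

Fallback: it sets out from 12 and comes back at 17, and removes the regiochemical question instead of answering it with a catalyst.
- MnO2 in CH2Cl2 oxidises only the benzylic C4 hydroxyl to (2R,3R)-2-[3,4-bis(TBSO)phenyl]-3-hydroxy-5,7-bis(TIPSO)chroman-4-one F6.
- Its single hydroxyl is acylated with 16 (pyridine, DMAP cat.) to (2R,3R)-2-[3,4-bis(TBSO)phenyl]-4-oxo-5,7-bis(TIPSO)chroman-3-yl 3,4,5-tris(TBSO)benzoate F7.
- LiBH(s-Bu)3 at −78 °C, attacking the ketone along the equatorial trajectory, should give the pseudoaxial C4 alcohol 17 (3,4-cis).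

## Further compounds

F1 | step 8 | methyl (2R)-2-[3,4-bis(tert-butyldimethylsilyloxy)phenyl]-2-[2-ethenyl-3,5-bis(triisopropylsilyloxy)phenoxy]acetate | COC(=O)[C@@H](c1ccc(O[Si](C)(C)C(C)(C)C)c(O[Si](C)(C)C(C)(C)C)c1)Oc1cc(O[Si](C(C)C)(C(C)C)C(C)C)cc(O[Si](C(C)C)(C(C)C)C(C)C)c1C=C
F2 | step 8 | 1-{[(1S)-1-[3,4-bis(tert-butyldimethylsilyloxy)phenyl]prop-2-en-1-yl]oxy}-2-ethenyl-3,5-bis(triisopropylsilyloxy)benzene | C=C[C@@H](c1ccc(O[Si](C)(C)C(C)(C)C)c(O[Si](C)(C)C(C)(C)C)c1)Oc1cc(O[Si](C(C)C)(C(C)C)C(C)C)cc(O[Si](C(C)C)(C(C)C)C(C)C)c1C=C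
F3 | step 8 | (2S)-2-[3,4-bis(tert-butyldimethylsilyloxy)phenyl]-5,7-bis(triisopropylsilyloxy)-2H-chromene | C1=C[C@@H](c2ccc(O[Si](C)(C)C(C)(C)C)c(O[Si](C)(C)C(C)(C)C)c2)Oc2cc(O[Si](C(C)C)(C(C)C)C(C)C)cc(O[Si](C(C)C)(C(C)C)C(C)C)c21
F4 | step 5 | methyl (2Z)-2-[3,4-bis(tert-butyldimethylsilyloxy)phenyl]-2-(2-tosylhydrazinylidene)acetate | COC(=O)/C(=N\NS(=O)(=O)c1ccc(C)cc1)c1ccc(O[Si](C)(C)C(C)(C)C)c(O[Si](C)(C)C(C)(C)C)c1
F5 | step 5 | methyl 2-diazo-2-[3,4-bis(tert-butyldimethylsilyloxy)phenyl]acetate | COC(=O)C(=[N+]=[N-])c1ccc(O[Si](C)(C)C(C)(C)C)c(O[Si](C)(C)C(C)(C)C)c1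
F6 | step 11 | (2R,3R)-2-[3,4-bis(tert-butyldimethylsilyloxy)phenyl]-3-hydroxy-5,7-bis(triisopropylsilyloxy)chroman-4-one | O[C@@H]1[C@@H](c2ccc(O[Si](C)(C)C(C)(C)C)c(O[Si](C)(C)C(C)(C)C)c2)Oc2cc(O[Si](C(C)C)(C(C)C)C(C)C)cc(O[Si](C(C)C)(C(C)C)C(C)C)c2C1=O
F7 | step 11 | (2R,3R)-2-[3,4-bis(tert-butyldimethylsilyloxy)phenyl]-4-oxo-5,7-bis(triisopropylsilyloxy)chroman-3-yl 3,4,5-tris(tert-butyldimethylsilyloxy)benzoate | O=C(O[C@@H]1[C@@H](c2ccc(O[Si](C)(C)C(C)(C)C)c(O[Si](C)(C)C(C)(C)C)c2)Oc2cc(O[Si](C(C)C)(C(C)C)C(C)C)cc(O[Si](C(C)C)(C(C)C)C(C)C)c2C1=O)c1cc(O[Si](C)(C)C(C)(C)C)c(O[Si](C)(C)C(C)(C)C)c(O[Si](C)(C)C(C)(C)C)c1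
A1 | alternative 1 | (2R,3S)-2-[3,4-bis(tert-butyldimethylsilyloxy)phenyl]-5,7-bis(triisopropylsilyloxy)chroman-3-yl 3,4,5-tris(tert-butyldimethylsilyloxy)benzoate | O=C(O[C@@H]1[C@@H](c2ccc(O[Si](C)(C)C(C)(C)C)c(O[Si](C)(C)C(C)(C)C)c2)Oc2cc(O[Si](C(C)C)(C(C)C)C(C)C)cc(O[Si](C(C)C)(C(C)C)C(C)C)c2C1)c1cc(O[Si](C)(C)C(C)(C)C)c(O[Si](C)(C)C(C)(C)C)c(O[Si](C)(C)C(C)(C)C)c1
A2 | alternative 2 | (2R,3R)-3-[3,4-bis(tert-butyldimethylsilyloxy)phenyl]-3-[3,5-bis(triisopropylsilyloxy)phenoxy]-1-oxopropan-2-yl 3,4,5-tris(tert-butyldimethylsilyloxy)benzoate | O=C(O[C@@H](C=O)[C@@H](c1ccc(O[Si](C)(C)C(C)(C)C)c(O[Si](C)(C)C(C)(C)C)c1)Oc1cc(O[Si](C(C)C)(C(C)C)C(C)C)cc(O[Si](C(C)C)(C(C)C)C(C)C)c1)c1cc(O[Si](C)(C)C(C)(C)C)c(O[Si](C)(C)C(C)(C)C)c(O[Si](C)(C)C(C)(C)C)c1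
A3 | alternative 3 | (6E)-6-(methoxymethylidene)-3,5-bis(triisopropylsilyloxy)cyclohexa-2,4-dien-1-one | CO/C=C1/C(=O)C=C(O[Si](C(C)C)(C(C)C)C(C)C)C=C1O[Si](C(C)C)(C(C)C)C(C)C
A4 | alternative 3 | (E)-2-[3,4-bis(tert-butyldimethylsilyloxy)phenyl]ethenyl 3,4,5-tris(tert-butyldimethylsilyloxy)benzoate | O=C(O/C=C/c1ccc(O[Si](C)(C)C(C)(C)C)c(O[Si](C)(C)C(C)(C)C)c1)c1cc(O[Si](C)(C)C(C)(C)C)c(O[Si](C)(C)C(C)(C)C)c(O[Si](C)(C)C(C)(C)C)c1
A5 | alternative 3 | (2R,3S,4S)-2-[3,4-bis(tert-butyldimethylsilyloxy)phenyl]-4-methoxy-5,7-bis(triisopropylsilyloxy)chroman-3-yl 3,4,5-tris(tert-butyldimethylsilyloxy)benzoate | O=C(O[C@@H]1[C@@H](c2ccc(O[Si](C)(C)C(C)(C)C)c(O[Si](C)(C)C(C)(C)C)c2)Oc2cc(O[Si](C(C)C)(C(C)C)C(C)C)cc(O[Si](C(C)C)(C(C)C)C(C)C)c2[C@@H]1OC)c1cc(O[Si](C)(C)C(C)(C)C)c(O[Si](C)(C)C(C)(C)C)c(O[Si](C)(C)C(C)(C)C)c1
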